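## The problem

The target 31 is a 14-membered carbocycle (C1–C14) with an isopropenyl group on C1. A γ-butyrolactone (C4, C5, C6, O, C20) bridges C4 and C6, and its α-carbon C4 is joined to C3 by an exocyclic E-alkene. The southern edge carries a β-keto ester (C8), a 1,3-diketone (C9, C11) and a trisubstituted epoxide (C12, C13) in which C11 and C14 are cis.

Five stereocentres must be set: C1 (R), C6 (S), C8 (S), C12 (S) and C13 (S). C1 and C6 are isolated from each other and from the rest by sp2 atoms and methylene groups, so neither can steer another centre; both are best taken from the chiral pool. C8 lies between the ester and the C9 carbonyl and is configurationally labile as soon as C9 is a ketone, so C9 has to stay a protected carbinol until the last step. C12 and C13 have no nearby controller other than the ring itself.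

The epoxy ketone, the α-alkylidene lactone (a Michael acceptor with acidic protons at C2), the methyl ester and the isopropenyl group rule out ozone, hydrogenation, strong nucleophiles and strong acid late in the route. The carbocycle contains no heteroatom, so it must be closed by C–C bond formation on a chain with several enolisable positions.

The enabling feature is the unit C11(=O)–C12(CH3)(O)–C13: a glycidic ketone is the Darzens product of an α-chloro ketone (C11/C12) and an aldehyde (C13). One anionic cascade can therefore form C12–C13, the carbocycle and the oxirane.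

## Retrosynthesis

**End game (31 ⇐ 30 ⇐ 29).** No skeletal bond is cut. The C9 ketone is taken back to a carbinol and then to its silyl ether in 29. This removes the β,δ-diketo ester, the only arrangement in which C8 can epimerise, from every earlier intermediate. The forward steps need a fluoride desilylation and a neutral oxidation that leave the epoxy ketone and C8 alone.

**Ring and epoxide (29 ⇐ 27).** The C12–C13 bond and the C12–O bond of the oxirane are cut; the C13–O bond is the aldehyde carbonyl of 27. The neighbouring cuts are worse. Closure at C3=C4 would need lactone enolate chemistry next to a finished epoxy ketone. Closure at C8–C9 or C9–C10 would put an enolate or an aldehyde beside the labile C8. The chosen cut removes the macrocycle, the oxirane and two stereocentres at once and leaves an acyclic chain with only C1, C6, C8 and the spectator C9. The forward reaction must enolise at C12 only, close a 14-membered ring, give the syn chlorohydrin and displace chloride with inversion.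

**Unmasking (27 ⇐ 26 ⇐ 25 ⇐ 24).** The aldehyde is carried as a dimethyl acetal and the chloro ketone as a chlorohydrin triethylsilyl ether. Both survive enolate and olefination chemistry. They are released in the order silyl ether, oxidation, acetal, so that a free C11 hydroxyl never meets acid (it could lactonise onto the C8 ester).

**Fragment union (24 ⇐ 23 + 6).** The C3=C4 alkene is cut by a Horner–Wadsworth–Emmons disconnection into lactone phosphonate 23 and aldehyde 6. This is the only cut that divides the chain into two pieces of similar size, each with its own chiral-pool stereocentre. The forward reaction must give the E isomer.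

**Western aldehyde (6 ⇐ 5 ⇐ 4 ⇐ 2 ⇐ 1).** Aldehyde 6 is a 3-isopropenylglutaraldehyde with differentiated ends. (S)-Carvone 1 holds it as a ring; excising C2 with its methyl (via epoxide 2) leaves the ketone carbon as the acid of 4 and the β-carbon as its aldehyde. The S enantiomer places the ketone-derived arm at C2–C3 and the aldehyde-derived arm at C14–C13, so the future C13 can be masked (5) while C3 is adjusted to the aldehyde.

**C8–C9 bond (23 ⇐ 21 ⇐ 20 ⇐ 19 ⇐ 14 + 18).** The aldol bond C8–C9 is cut. The alternative C9–C10 aldol would require an α-formyl ester at C8, which enolises and loses the stereocentre. Alkylation at C7–C8 would need an unreactive β-oxygenated electrophile. An auxiliary-bound enolate (14) is formed by soft enolisation, which the lactone survives, and sets C8 absolutely. Aldehyde 18 brings C9–C12 with the chlorine already in place, so no regioselective chlorination is needed later.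

**Lactone acid (14 ⇐ 12 + 13; 12 ⇐ 11 ⇐ 9 ⇐ 8 ⇐ 7).** The C7=C8 bond of enoate 11 is a Wittig disconnection to the aldehyde of hydroxymethyl lactone 9. Lactone 9 is the nitrous acid/borane product (via 8) of D-glutamic acid 7, which supplies C20, C4–C7 and the C6 configuration.

**Chlorohydrin aldehyde (18 ⇐ 17 ⇐ 16 ⇐ 15).** The C10–C11 bond is cut to allyl metal plus 2-chloropropanal 15; the terminal alkene of 17 is the latent C9 aldehyde. The C11 and C12 configurations are irrelevant because C11 becomes a ketone and C12 an enolate carbon.

## Roads not taken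

**Alternative 1: three-component lactone annulation.** The cut is inside the lactone: C4–C5, O–C20 and C3=C4. In the forward step a sodium phosphonoacetate opens a terminal C5–C6 epoxide, the C6 alkoxide lactonises, and the phosphono lactone anion olefinates a C3 aldehyde in the same flask to give A1.
- Merits: three components join in one pot; C6 comes from an enantiopure epoxide; the C12–C13 epoxide is already present as a glycidic ester made earlier under reagent control.
- Weak points: the step builds the lactone, not the carbocycle. A1 still lacks the 14-membered ring, the C10–C11 bond and the C8 ester. Closing C10–C11 means acylating a methyl ketone enolate with a glycidic ester, and the ester then has to be introduced at C8 of a 1,3-diketone whose C10 position is more acidic. C8 would end under thermodynamic control.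
- Comparison: this road is better in lactone step economy (the chosen route spends steps 5–9, 16 and 17 on it) and in control of the epoxide configuration. The chosen plan sets against it a ring closure that is solved together with the epoxide, and a C8 centre fixed by an auxiliary and protected until the last step.

**Alternative 2: metathesis at C2=C3, then alkene shift.** The cut is the C2=C3 alkene of a β,γ-unsaturated lactone. Second-generation Grubbs catalyst joins a vinyl group on C1 to an α-vinyl group on the lactone, closing the ring to A2 with loss of ethylene.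
- Merits: ring-closing metathesis is the most reliable macrocyclisation available, runs under neutral conditions and tolerates the epoxy ketone. As a ring closure it is clearly better precedented than the chosen one.
- Weak points: A2 is not the target. The alkene must move from C2=C3 into conjugation at C3=C4 with E geometry. Base would first enolise C10 and C8 (scrambling C8) and can equally move the alkene towards C1, into conjugation with the isopropenyl group. A metal hydride catalyst has the same choice. All five stereocentres, including the epoxide, must be made beforehand in separate steps, and the extra α-stereocentre of the vinyl lactone is built only to be destroyed.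
- Comparison: the chosen plan gives up the safer ring closure. In return the closure creates C12 and C13 and leaves nothing to isomerise on a triketone-bearing macrocycle.

**Alternative 3: nitrile oxide–alkyne macrocyclisation.** The cut is C9–C10 and O–C11 of an isoxazole that masks the 1,3-diketone. A nitrile oxide generated at C9 from an aldoxime with NaOCl adds to a terminal alkyne C10≡C11 on an ethynyl oxirane, closing the isoxazole and the carbocycle to A3.
- Merits: intramolecular nitrile oxide cycloadditions close large rings well and give the 3,5-disubstituted isoxazole needed here. The diketone arrives at the right oxidation level with C10 protected, and the epoxide can again be made in advance under reagent control. In these respects the road is as good as or better than the chosen one.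
- Weak points: the aldoxime at C9 is the oxime of an α-formyl ester, so C8 is labile from the start and again at the nitrile oxide stage. Unmasking needs N–O reduction (Mo(CO)6 or Raney nickel) and enaminone hydrolysis next to an epoxide, an alkylidene lactone and an isopropenyl group.
- Comparison: the chosen plan pays with a protecting group and two redox steps at C9. It gains a C8 centre that is never adjacent to a carbonyl before the final step, and an end game limited to fluoride and a neutral oxidant.

Key step: step 21

Remarks on the chemistry:
- Atom numbers C1–C14 and C20 are those of the target.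
- C9 is a spectator centre that ends as a ketone; the syn aldol of step 13 makes it 9R.
- Aldehyde 18 is racemic, so C11 and C12 are carried as diastereomer mixtures that converge in steps 19 and 21.
- 2-Chloropropanal 15 is taken as the commercial racemate.

## Route

Step 1
Reactants: 1 (S)-carvone
Product: 2 (1S,4S,6S)-1-methyl-4-(prop-1-en-2-yl)-7-oxabicyclo[4.1.0]heptan-2-one
Conditions: 30% H2O2, NaOH (cat.), MeOH, 0 °C
Reagents that add atoms: hydrogen peroxide, OO
Why: Weitz–Scheffer nucleophilic epoxidation attacks only the electron-poor enone alkene and leaves the isopropenyl group alone. The hydroperoxide adds anti to the C5 substituent, so the epoxide forms trans to the isopropenyl group.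

Step 2
Reactants: 2 (1S,4S,6S)-1-methyl-4-(prop-1-en-2-yl)-7-oxabicyclo[4.1.0]heptan-2-one
Product: 4 (3S)-5-oxo-3-(prop-1-en-2-yl)pentanoic acid, via ketodiol 3 (not isolated)
Conditions: H5IO6 (2.5 equiv), THF/H2O, 0 °C → rt
Reagents that add atoms: water, O; periodic acid, OI(O)(O)(O)(O)=O
Why: The acidic medium hydrates the epoxide to ketodiol 3, and periodate glycol and α-dicarbonyl cleavage excises the methyl-bearing carbon as acetic acid. The former ketone carbon becomes the acid and the former epoxide CH the aldehyde; the stereocentre is not involved.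

Step 3
Reactants: 4 (3S)-5-oxo-3-(prop-1-en-2-yl)pentanoic acid
Product: 5 methyl (3S)-5,5-dimethoxy-3-(prop-1-en-2-yl)pentanoate
Conditions: HC(OMe)3, MeOH, TsOH·H2O (cat.), rt
Reagents that add atoms: methanol, CO; trimethyl orthoformate, COC(OC)OC
Why: Fischer esterification and acetalisation run in one flask, driven by the orthoester as water scavenger. This differentiates the two chain ends: future C3 as ester, future C13 as acetal.

Step 4
Reactants: 5 methyl (3S)-5,5-dimethoxy-3-(prop-1-en-2-yl)pentanoate
Product: 6 (3R)-5,5-dimethoxy-3-(prop-1-en-2-yl)pentanal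
Conditions: i-Bu2AlH (1.05 equiv), CH2Cl2, −78 °C; aq. KNaC4H4O6
Reagents that add atoms: none
Why: Partial ester reduction at low temperature stops at the aluminium hemiacetal, which releases the aldehyde on work-up. Acetal and alkene are inert; the descriptor changes only because the priorities change.

Step 5
Reactants: 7 D-glutamic acid
Product: 8 (2R)-5-oxotetrahydrofuran-2-carboxylic acid
Conditions: NaNO2, aq. HCl, 0 °C → rt
Reagents that add atoms: none
Why: Diazotisation is followed by displacement of N2 by the α-carboxylate and opening of the α-lactone by the γ-carboxylate. This double inversion gives the lactone with net retention.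

Step 6
Reactants: 8 (2R)-5-oxotetrahydrofuran-2-carboxylic acid
Product: 9 (5R)-5-(hydroxymethyl)dihydrofuran-2(3H)-one
Conditions: BH3·SMe2, THF, 0 °C → rt; MeOH, then aqueous work-up
Reagents that add atoms: none
Why: Borane reduces the free carboxylic acid through its acyloxyborane much faster than the lactone; this is a standard chemoselective reduction.

Step 7
Reactants: 9 (5R)-5-(hydroxymethyl)dihydrofuran-2(3H)-one
Product: 11 benzyl (2E)-3-[(2R)-5-oxotetrahydrofuran-2-yl]prop-2-enoate, via lactone aldehyde 10 (not isolated)
Conditions: Dess–Martin periodinane, pyridine, CH2Cl2, 0 °C → rt; then Ph3P=CHCO2Bn, rt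
Reagents that add atoms: benzyl (triphenylphosphoranylidene)acetate, O=C(OCc1ccccc1)C=P(c1ccccc1)(c1ccccc1)c1ccccc1
Why: The α-oxygenated aldehyde 10 is formed without strong base and trapped at once by the stabilised ylide (Wittig reaction), so it cannot epimerise or hydrate. The alkene geometry does not matter because the double bond is saturated in the next step.

Step 8
Reactants: 11 benzyl (2E)-3-[(2R)-5-oxotetrahydrofuran-2-yl]prop-2-enoate
Product: 12 3-[(2S)-5-oxotetrahydrofuran-2-yl]propanoic acid
Conditions: H2 (1 atm), Pd/C (10% Pd on carbon), EtOAc, rt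
Reagents that add atoms: none
Why: One heterogeneous hydrogenation saturates the enoate and hydrogenolyses the benzyl ester. The conditions are neutral, so the lactone is never opened; opening would make the two three-carbon arms on C6 equivalent and racemise the centre.

Step 9
Reactants: 12 3-[(2S)-5-oxotetrahydrofuran-2-yl]propanoic acid; 13 (4S)-4-benzyl-1,3-thiazolidine-2-thione
Product: 14 (4S)-4-benzyl-3-{3-[(2S)-5-oxotetrahydrofuran-2-yl]propanoyl}-1,3-thiazolidine-2-thione
Conditions: EDC·HCl, DMAP (cat.), CH2Cl2, 0 °C → rt
Reagents that add atoms: none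
Why: Carbodiimide/DMAP N-acylation (Steglich-type) is the standard entry to N-acyl thiazolidinethiones and leaves the lactone untouched.

Step 10
Reactants: 15 2-chloropropanal
Product: 16 5-chlorohex-1-en-4-ol (racemic; both diastereomers)
Conditions: CH2=CHCH2MgBr, Et2O, −78 °C; aq. NH4Cl at −78 °C
Reagents that add atoms: allylmagnesium bromide, C=CC[Mg]Br
Why: Grignard 1,2-addition to the α-chloro aldehyde at low temperature gives the chlorohydrin without epoxide closure. The new carbinol carbon later becomes the C11 ketone, so its configuration does not matter.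

Step 11
Reactants: 16 5-chlorohex-1-en-4-ol
Product: 17 [(5-chlorohex-1-en-4-yl)oxy]triethylsilane
Conditions: Et3SiCl, imidazole, CH2Cl2, 0 °C → rt
Reagents that add atoms: chlorotriethylsilane, CC[Si](Cl)(CC)CC
Why: Standard silylation. The triethylsilyl ether blocks epoxide formation from the chlorohydrin and can later be removed in the presence of a tert-butyldimethylsilyl ether.

Step 12
Reactants: 17 [(5-chlorohex-1-en-4-yl)oxy]triethylsilane
Product: 18 4-chloro-3-[(triethylsilyl)oxy]pentanal
Conditions: O3, CH2Cl2, −78 °C; then PPh3
Reagents that add atoms: ozone, [O-][O+]=O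
Why: Ozonolysis with reductive work-up turns the terminal alkene into the C9 aldehyde. No other alkene is present at this stage.

Step 13
Reactants: 14 (4S)-4-benzyl-3-{3-[(2S)-5-oxotetrahydrofuran-2-yl]propanoyl}-1,3-thiazolidine-2-thione; 18 4-chloro-3-[(triethylsilyl)oxy]pentanal
Product: 19 (4S)-4-benzyl-3-[(2S,3R)-6-chloro-3-hydroxy-2-{[(2R)-5-oxotetrahydrofuran-2-yl]methyl}-5-(triethylsilyloxy)heptanoyl]-1,3-thiazolidine-2-thione
Conditions: TiCl4 (1.05 equiv), i-Pr2NEt (1.1 equiv), N-methylpyrrolidin-2-one (1 equiv), CH2Cl2, 0 °C; then 18, −78 → 0 °C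
Reagents that add atoms: none
Why: Soft enolisation with TiCl4 and amine acts only on the thioimide and gives the Z chlorotitanium enolate; the lactone is not enolised. With the added donor the non-chelated Evans-syn transition state operates (Crimmins variant of the Evans aldol), and the (4S)-benzyl group directs the aldehyde to the face that gives 8S and 9R. The remote racemic centres of 18 have no influence, so 19 is a mixture only at C11 and C12.

Step 14
Reactants: 19 the aldol adduct
Product: 20 methyl (2S,3R)-6-chloro-3-hydroxy-2-{[(2R)-5-oxotetrahydrofuran-2-yl]methyl}-5-(triethylsilyloxy)heptanoate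
Conditions: MeOH, imidazole, CH2Cl2, rt
Reagents that add atoms: methanol, CO
Why: The N-acyl thiazolidinethione is an activated amide, so imidazole-catalysed methanolysis displaces the auxiliary at room temperature. The medium is too mild for lactone opening or retro-aldol cleavage.

Step 15
Reactants: 20 the β-hydroxy methyl ester
Product: 21 methyl (2S,3R)-3-[tert-butyl(dimethyl)silyloxy]-6-chloro-2-{[(2R)-5-oxotetrahydrofuran-2-yl]methyl}-5-(triethylsilyloxy)heptanoate
Conditions: t-BuMe2SiOTf, 2,6-lutidine, CH2Cl2, −78 → 0 °C
Reagents that add atoms: tert-butyldimethylsilyl trifluoromethanesulfonate, CC(C)(C)[Si](C)(C)OS(=O)(=O)C(F)(F)F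
Why: Silyl triflate with lutidine silylates the hindered C9 carbinol without base strong enough for retro-aldol. The triethylsilyl ether at C11 is stable to these conditions.

Step 16
Reactants: 21 the bis-silyl ether
Product: 23 methyl (2S,3R)-3-[tert-butyl(dimethyl)silyloxy]-6-chloro-2-{[(2S)-4-(diethoxyphosphoryl)-5-oxotetrahydrofuran-2-yl]methyl}-5-(triethylsilyloxy)heptanoate (C4 epimers), via phosphonite 22 (not isolated)
Conditions: LiN(i-Pr)2 (1.1 equiv), THF, −78 °C; ClP(OEt)2; then 30% H2O2, 0 °C
Reagents that add atoms: diethyl chlorophosphite, CCOP(Cl)OCC; hydrogen peroxide, OO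
Why: The lactone α-CH2 is several pKa units more acidic and far less hindered than the tertiary C8–H of the ester, so one equivalent of amide base gives the lactone enolate. The soft chlorophosphite is attacked at carbon, and peroxide oxidises the trivalent phosphorus of 22 to the phosphonate (α-phosphonylation of a lactone enolate).

Step 17
Reactants: 23 the lactone phosphonate; 6 (3R)-5,5-dimethoxy-3-(prop-1-en-2-yl)pentanal
Product: 24 methyl (2S,3R)-3-[tert-butyl(dimethyl)silyloxy]-6-chloro-2-({(2S,4E)-4-[(3R)-5,5-dimethoxy-3-(prop-1-en-2-yl)pentylidene]-5-oxotetrahydrofuran-2-yl}methyl)-5-(triethylsilyloxy)heptanoate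
Conditions: LiCl, DBU, MeCN, 0 °C → rt
Reagents that add atoms: none
Why: Horner–Wadsworth–Emmons olefination under mild LiCl/amine conditions leaves the C8 ester and the β-silyloxy group alone. The stabilised phosphonate should give mainly the E alkylidene lactone, with the chain turned away from the lactone carbonyl.

Step 18
Reactants: 24 the coupled acetal
Product: 25 methyl (2S,3R)-3-[tert-butyl(dimethyl)silyloxy]-6-chloro-2-({(2S,4E)-4-[(3R)-5,5-dimethoxy-3-(prop-1-en-2-yl)pentylidene]-5-oxotetrahydrofuran-2-yl}methyl)-5-hydroxyheptanoate
Conditions: HF·pyridine, pyridine, THF, 0 °C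
Reagents that add atoms: none
Why: Buffered fluoride cleaves the triethylsilyl ether much faster than the hindered tert-butyldimethylsilyl ether and does not touch the acetal. No acid is present that could lactonise the freed C11 hydroxyl onto the C8 ester.

Step 19
Reactants: 25 the C11 chlorohydrin
Product: 26 methyl (2S,3R)-3-[tert-butyl(dimethyl)silyloxy]-6-chloro-2-({(2S,4E)-4-[(3R)-5,5-dimethoxy-3-(prop-1-en-2-yl)pentylidene]-5-oxotetrahydrofuran-2-yl}methyl)-5-oxoheptanoate (C12 epimers)
Conditions: Dess–Martin periodinane, pyridine, CH2Cl2, 0 °C → rt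
Reagents that add atoms: none
Why: Dess–Martin oxidation converts chlorohydrins into α-chloro ketones under buffered conditions. Both C11 epimers converge on the ketone.

Step 20
Reactants: 26 the α-chloro ketone acetal
Product: 27 methyl (2S,3R)-3-[tert-butyl(dimethyl)silyloxy]-6-chloro-5-oxo-2-({(2S,4E)-5-oxo-4-[(3R)-5-oxo-3-(prop-1-en-2-yl)pentylidene]tetrahydrofuran-2-yl}methyl)heptanoate (C12 epimers)
Conditions: TsOH·H2O (cat.), acetone/H2O, rt
Reagents that add atoms: water, O
Why: Mild aqueous acid with acetone as acceptor hydrolyses the dimethyl acetal. The secondary tert-butyldimethylsilyl ether, the α-chloro ketone, the esters and the alkenes survive.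

Step 21
Reactants: 27 the seco chloro ketone aldehyde
Product: 29 (1R,3E,6S,8S,9R,12S,13S)-macrocyclic epoxy ketone carrying the C9 tert-butyldimethylsilyl ether, via lithium chlorohydrin alkoxide 28 (not isolated)
Conditions: 27 (2 mM in THF), LiN(SiMe3)2 (1.05 equiv, slow addition), −78 °C, then → 0 °C
Reagents that add atoms: none
Why: Proposed new method: LiN(SiMe3)2 removes the C12 proton, the most acidic one because it is flanked by the ketone and by chlorine; the lithium chloro-enolate (O and Cl on the same side, bridged by lithium) adds to the C13 aldehyde through a closed six-membered transition state, and alkoxide 28 then displaces chloride from C12 with inversion; the closest known reaction types are the intermolecular Darzens condensation of α-chloro ketone enolates with aldehydes and macrocyclising aldol reactions of amide-base enolates. The 14-membered carbocycle closes in the aldol step (14-exo-trig) and the oxirane in the displacement (3-exo-tet). The relative configuration at C12/C13 comes from the syn chlorohydrin (Cl and O syn), which after inversion at C12 places C11 and C14 cis on the oxirane; it is controlled by the enolate geometry and the chair-like aldol transition state. The absolute sense relative to C1 is controlled only by the conformation of the tether, in which the E-alkylidene lactone is rigid and the isopropenyl group on C1 sits β to the aldehyde; this facial selectivity is the least secure element. The step needs enolisation at C12 rather than at C10, C14 or C8, and ring closure rather than oligomerisation. The first rests on acidity and on funnelling, since other enolates can be re-protonated while oxirane closure is irreversible; the second rests on slow addition of base to a 2 mM solution. Once C12 is a quaternary oxirane carbon it can no longer epimerise.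

Step 22
Reactants: 29 the macrocyclic silyl ether
Product: 30 (1R,3E,6S,8S,9R,12S,13S)-macrocyclic epoxy ketone with free C9 hydroxyl
Conditions: HF·pyridine, pyridine, THF, 0 °C → rt
Reagents that add atoms: none
Why: Pyridine-buffered HF·pyridine cleaves the secondary silyl ether by fluoride attack at silicon. The buffered medium is mild enough for the oxirane, the β-hydroxy ketone and the lactone.

Step 23
Reactants: 30 the C9 alcohol
Product: 31 the target, (1R,3E,6S,8S,12S,13S)
Conditions: Dess–Martin periodinane, pyridine, CH2Cl2, 0 °C; cold neutral work-up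
Reagents that add atoms: none
Why: Dess–Martin oxidation is the standard way from a β-hydroxy ketone to a 1,3-diketone and runs without base or acid strong enough to open the oxirane. C8 becomes acidic only in the product, so the cold buffered work-up should preserve the configuration set in step 13.

## Compound list

1 | (S)-carvone, (5S)-2-methyl-5-(prop-1-en-2-yl)cyclohex-2-en-1-one | CC1=CC[C@@H](CC1=O)C(C)=C | starting material
2 | (1S,4S,6S)-1-methyl-4-(prop-1-en-2-yl)-7-oxabicyclo[4.1.0]heptan-2-one | C[C@]12O[C@H]1C[C@@H](CC2=O)C(C)=C | intermediate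
3 | (2S,3R,5S)-2,3-dihydroxy-2-methyl-5-(prop-1-en-2-yl)cyclohexan-1-one (ketodiol) | C[C@]1(O)[C@H](O)C[C@@H](CC1=O)C(C)=C | intermediate (not isolated)
4 | (3S)-5-oxo-3-(prop-1-en-2-yl)pentanoic acid | O=CC[C@@H](CC(=O)O)C(C)=C | intermediate
5 | methyl (3S)-5,5-dimethoxy-3-(prop-1-en-2-yl)pentanoate | COC(OC)C[C@@H](CC(=O)OC)C(C)=C | intermediate
6 | (3R)-5,5-dimethoxy-3-(prop-1-en-2-yl)pentanal | COC(OC)C[C@@H](CC=O)C(C)=C | intermediate
7 | D-glutamic acid | N[C@H](CCC(=O)O)C(=O)O | starting material
8 | (2R)-5-oxotetrahydrofuran-2-carboxylic acid | O=C1CC[C@H](C(=O)O)O1 | intermediate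
9 | (5R)-5-(hydroxymethyl)dihydrofuran-2(3H)-one | O=C1CC[C@H](CO)O1 | intermediate
10 | (2R)-5-oxotetrahydrofuran-2-carbaldehyde (lactone aldehyde) | O=C1CC[C@H](C=O)O1 | intermediate (not isolated)
11 | benzyl (2E)-3-[(2R)-5-oxotetrahydrofuran-2-yl]prop-2-enoate | O=C1CC[C@H](/C=C/C(=O)OCc2ccccc2)O1 | intermediate
12 | 3-[(2S)-5-oxotetrahydrofuran-2-yl]propanoic acid | O=C1CC[C@H](CCC(=O)O)O1 | intermediate
13 | (4S)-4-benzyl-1,3-thiazolidine-2-thione | S=C1N[C@@H](Cc2ccccc2)CS1 | starting material
14 | (4S)-4-benzyl-3-{3-[(2S)-5-oxotetrahydrofuran-2-yl]propanoyl}-1,3-thiazolidine-2-thione | O=C1CC[C@H](CCC(=O)N2[C@@H](Cc3ccccc3)CSC2=S)O1 | intermediate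
15 | 2-chloropropanal (racemic) | CC(Cl)C=O | starting material
16 | 5-chlorohex-1-en-4-ol (racemic, both diastereomers) | C=CCC(O)C(C)Cl | intermediate
17 | [(5-chlorohex-1-en-4-yl)oxy]triethylsilane | C=CCC(O[Si](CC)(CC)CC)C(C)Cl | intermediate
18 | 4-chloro-3-[(triethylsilyl)oxy]pentanal | O=CCC(O[Si](CC)(CC)CC)C(C)Cl | intermediate
19 | (4S)-4-benzyl-3-[(2S,3R)-6-chloro-3-hydroxy-2-{[(2R)-5-oxotetrahydrofuran-2-yl]methyl}-5-(triethylsilyloxy)heptanoyl]-1,3-thiazolidine-2-thione (8S,9R; C11/C12 mixture) | O=C1CC[C@H](C[C@H](C(=O)N2[C@@H](Cc3ccccc3)CSC2=S)[C@H](O)CC(O[Si](CC)(CC)CC)C(C)Cl)O1 | intermediate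
20 | methyl (2S,3R)-6-chloro-3-hydroxy-2-{[(2R)-5-oxotetrahydrofuran-2-yl]methyl}-5-(triethylsilyloxy)heptanoate | O=C1CC[C@H](C[C@H](C(=O)OC)[C@H](O)CC(O[Si](CC)(CC)CC)C(C)Cl)O1 | intermediate
21 | methyl (2S,3R)-3-[tert-butyl(dimethyl)silyloxy]-6-chloro-2-{[(2R)-5-oxotetrahydrofuran-2-yl]methyl}-5-(triethylsilyloxy)heptanoate | O=C1CC[C@H](C[C@H](C(=O)OC)[C@H](O[Si](C)(C)C(C)(C)C)CC(O[Si](CC)(CC)CC)C(C)Cl)O1 | intermediate
22 | methyl (2S,3R)-3-[tert-butyl(dimethyl)silyloxy]-6-chloro-2-{[(2S)-4-(diethoxyphosphanyl)-5-oxotetrahydrofuran-2-yl]methyl}-5-(triethylsilyloxy)heptanoate (phosphonite) | CCOP(OCC)C1C[C@H](C[C@H](C(=O)OC)[C@H](O[Si](C)(C)C(C)(C)C)CC(O[Si](CC)(CC)CC)C(C)Cl)OC1=O | intermediate (not isolated)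
23 | methyl (2S,3R)-3-[tert-butyl(dimethyl)silyloxy]-6-chloro-2-{[(2S)-4-(diethoxyphosphoryl)-5-oxotetrahydrofuran-2-yl]methyl}-5-(triethylsilyloxy)heptanoate | CCOP(=O)(OCC)C1C[C@H](C[C@H](C(=O)OC)[C@H](O[Si](C)(C)C(C)(C)C)CC(O[Si](CC)(CC)CC)C(C)Cl)OC1=O | intermediate
24 | methyl (2S,3R)-3-[tert-butyl(dimethyl)silyloxy]-6-chloro-2-({(2S,4E)-4-[(3R)-5,5-dimethoxy-3-(prop-1-en-2-yl)pentylidene]-5-oxotetrahydrofuran-2-yl}methyl)-5-(triethylsilyloxy)heptanoate | COC(OC)C[C@@H](C/C=C1\C[C@H](C[C@H](C(=O)OC)[C@H](O[Si](C)(C)C(C)(C)C)CC(O[Si](CC)(CC)CC)C(C)Cl)OC1=O)C(C)=C | intermediate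
25 | methyl (2S,3R)-3-[tert-butyl(dimethyl)silyloxy]-6-chloro-2-({(2S,4E)-4-[(3R)-5,5-dimethoxy-3-(prop-1-en-2-yl)pentylidene]-5-oxotetrahydrofuran-2-yl}methyl)-5-hydroxyheptanoate | COC(OC)C[C@@H](C/C=C1\C[C@H](C[C@H](C(=O)OC)[C@H](O[Si](C)(C)C(C)(C)C)CC(O)C(C)Cl)OC1=O)C(C)=C | intermediate
26 | methyl (2S,3R)-3-[tert-butyl(dimethyl)silyloxy]-6-chloro-2-({(2S,4E)-4-[(3R)-5,5-dimethoxy-3-(prop-1-en-2-yl)pentylidene]-5-oxotetrahydrofuran-2-yl}methyl)-5-oxoheptanoate (C12 epimers) | COC(OC)C[C@@H](C/C=C1\C[C@H](C[C@H](C(=O)OC)[C@H](O[Si](C)(C)C(C)(C)C)CC(=O)C(C)Cl)OC1=O)C(C)=C | intermediate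
27 | seco chloro ketone aldehyde: methyl (2S,3R)-3-[tert-butyl(dimethyl)silyloxy]-6-chloro-5-oxo-2-({(2S,4E)-5-oxo-4-[(3R)-5-oxo-3-(prop-1-en-2-yl)pentylidene]tetrahydrofuran-2-yl}methyl)heptanoate (C12 epimers) | O=CC[C@@H](C/C=C1\C[C@H](C[C@H](C(=O)OC)[C@H](O[Si](C)(C)C(C)(C)C)CC(=O)C(C)Cl)OC1=O)C(C)=C | intermediate
28 | lithium alkoxide of the (1R,3E,6S,8S,9R,12R,13S)-12-chloro-13-hydroxy macrocycle (C9 silyl ether) | C=C(C)[C@@H]1C/C=C2\C[C@H](C[C@H](C(=O)OC)[C@H](O[Si](C)(C)C(C)(C)C)CC(=O)[C@](C)(Cl)[C@@H]([O-])C1)OC2=O.[Li+] | intermediate (not isolated)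
29 | (1R,3E,6S,8S,9R,12S,13S)-macrocyclic epoxy ketone, C9 tert-butyldimethylsilyl ether | C=C(C)[C@@H]1C/C=C2\C[C@H](C[C@H](C(=O)OC)[C@H](O[Si](C)(C)C(C)(C)C)CC(=O)[C@@]3(C)O[C@H]3C1)OC2=O | intermediate
30 | (1R,3E,6S,8S,9R,12S,13S)-macrocyclic epoxy ketone, free C9 hydroxyl | C=C(C)[C@@H]1C/C=C2\C[C@H](C[C@H](C(=O)OC)[C@H](O)CC(=O)[C@@]3(C)O[C@H]3C1)OC2=O | intermediate
31 | CNP0108136.1, (1R,3E,6S,8S,12S,13S) | C=C(C)[C@@H]1C/C=C2\C[C@H](C[C@H](C(=O)OC)C(=O)CC(=O)[C@@]3(C)O[C@H]3C1)OC2=O | target

## Step count and least certain steps

Total: 23 steps. Longest linear sequence: 16 steps (7 → 31; steps 5–9 and 13–23).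

**Step 21 (key step, the only step proposed as a new method).** Two things are most likely to go wrong. First, deprotonation at the aldehyde α-carbon C14 or at C10 may compete with enolisation at C12; this leads to intermolecular aldol oligomerisation, loss of the C9 silyloxy group by β-elimination, or Favorskii-type rearrangement. Second, the aldol may show poor simple or facial selectivity, because nothing but the ring conformation links C12/C13 to the existing centres; the result would be the trans-fused oxirane or the 12,13-bis-epimer.

The fallback uses only known reaction types, removes the strong base from the ring closure and separates aldol from oxirane formation. It sets out from 26, in which the aldehyde is still masked. The lithium enolate of 26 (LiN(SiMe3)2, THF, −78 °C) is brominated with N-bromosuccinimide to the α-bromo-α-chloro ketone acetal F1. Acetal hydrolysis as in step 20 gives the bromo chloro ketone aldehyde F2. SmI2 (2 equiv, THF, −78 °C, high dilution) reduces only the C–Br bond and gives the chloro-enolate of trivalent samarium regiospecifically. This enolate closes the ring by an intramolecular Reformatsky-type aldol addition, a reaction known for medium and large rings. The chlorohydrin diastereomers are separated at this point, and the (12R,13S) macrocyclic chlorohydrin F3 is closed with DBU in CH2Cl2 by stereospecific chloride displacement. The route is rejoined at 29.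

**Step 13.** The chlorotitanium aldol may lose syn selectivity, or TiCl4 may strip the triethylsilyl ether or trigger β-elimination in the β-silyloxy aldehyde 18; the lactone can also bind the Lewis acid. The fallback sets out from 12 and changes auxiliary and enolate type. Acid 12 is coupled with (4S)-4-benzyl-1,3-oxazolidin-2-one (pivaloyl chloride, Et3N, LiCl) to the oxazolidinone imide F4. The dibutylboron enolate (Bu2BOTf, i-Pr2NEt) of F4 adds to 18 in an Evans syn aldol to give the oxazolidinone aldol adduct F5 with the same 8S,9R configuration. Methanolysis with MeOMgBr in MeOH at 0 °C rejoins the route at 20.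

**Step 16.** The lactone enolate may attack the C8 ester intramolecularly (Claisen-type ring closure), or the base may deprotonate C8 and expel the C9 silyloxy group. The later olefination may also give too much Z isomer. The fallback sets out from 21 and avoids phosphorus and the long-lived enolate. The lithium enolate of 21 is generated at −78 °C and trapped within minutes by aldehyde 6, giving the β-hydroxy lactone aldol adduct F6 (mixture at C3 and C4). Mesylation (MeSO2Cl, Et3N) and E1cB elimination with DBU converge on the more stable E-alkylidene lactone. The route is rejoined at 24, bypassing 23 and step 17.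

**Step 2.** Hydration of the electron-poor epoxy ketone may be slow in the periodic acid medium; prolonged acid could then hydrate the isopropenyl group or drive the product into its cyclic acylal. The fallback sets out from 2 and uses a two-stage, non-aqueous glycol cleavage. Ketodiol 3 is isolated after hydrolysis with dilute aqueous HClO4 in THF and cleaved with Pb(OAc)4 in MeOH/CH2Cl2 at 0 °C. This gives the ester aldehyde methyl (3S)-5-oxo-3-(prop-1-en-2-yl)pentanoate F7; any free acid 4 formed alongside is esterified later. Treatment under the conditions of step 3 rejoins the route at 5.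

## Further compounds

F1 | step 21 | methyl (2S,3R)-6-bromo-3-[tert-butyl(dimethyl)silyloxy]-6-chloro-2-({(2S,4E)-4-[(3R)-5,5-dimethoxy-3-(prop-1-en-2-yl)pentylidene]-5-oxotetrahydrofuran-2-yl}methyl)-5-oxoheptanoate (α-bromo-α-chloro ketone acetal) | COC(OC)C[C@@H](C/C=C1\C[C@H](C[C@H](C(=O)OC)[C@H](O[Si](C)(C)C(C)(C)C)CC(=O)C(C)(Cl)Br)OC1=O)C(C)=C
F2 | step 21 | methyl (2S,3R)-6-bromo-3-[tert-butyl(dimethyl)silyloxy]-6-chloro-5-oxo-2-({(2S,4E)-5-oxo-4-[(3R)-5-oxo-3-(prop-1-en-2-yl)pentylidene]tetrahydrofuran-2-yl}methyl)heptanoate (bromo chloro ketone aldehyde) | O=CC[C@@H](C/C=C1\C[C@H](C[C@H](C(=O)OC)[C@H](O[Si](C)(C)C(C)(C)C)CC(=O)C(C)(Cl)Br)OC1=O)C(C)=C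
F3 | step 21 | (1R,3E,6S,8S,9R,12R,13S)-12-chloro-13-hydroxy macrocyclic ketone, C9 tert-butyldimethylsilyl ether (macrocyclic chlorohydrin) | C=C(C)[C@@H]1C/C=C2\C[C@H](C[C@H](C(=O)OC)[C@H](O[Si](C)(C)C(C)(C)C)CC(=O)[C@](C)(Cl)[C@@H](O)C1)OC2=O
F4 | step 13 | (4S)-4-benzyl-3-{3-[(2S)-5-oxotetrahydrofuran-2-yl]propanoyl}-1,3-oxazolidin-2-one (oxazolidinone imide) | O=C1CC[C@H](CCC(=O)N2[C@@H](Cc3ccccc3)COC2=O)O1
F5 | step 13 | (4S)-4-benzyl-3-[(2S,3R)-6-chloro-3-hydroxy-2-{[(2R)-5-oxotetrahydrofuran-2-yl]methyl}-5-(triethylsilyloxy)heptanoyl]-1,3-oxazolidin-2-one (oxazolidinone aldol adduct) | O=C1CC[C@H](C[C@H](C(=O)N2[C@@H](Cc3ccccc3)COC2=O)[C@H](O)CC(O[Si](CC)(CC)CC)C(C)Cl)O1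
F6 | step 16 | methyl (2S,3R)-3-[tert-butyl(dimethyl)silyloxy]-6-chloro-2-({(2R)-4-[(3R)-1-hydroxy-5,5-dimethoxy-3-(prop-1-en-2-yl)pentyl]-5-oxotetrahydrofuran-2-yl}methyl)-5-(triethylsilyloxy)heptanoate (β-hydroxy lactone aldol adduct) | COC(OC)C[C@@H](CC(O)C1C[C@H](C[C@H](C(=O)OC)[C@H](O[Si](C)(C)C(C)(C)C)CC(O[Si](CC)(CC)CC)C(C)Cl)OC1=O)C(C)=C
F7 | step 2 | methyl (3S)-5-oxo-3-(prop-1-en-2-yl)pentanoate | O=CC[C@@H](CC(=O)OC)C(C)=C
A1 | alternative 1 | E-alkylidene lactone with the glycidic ester arm on C1 and the ketal-protected butanone arm on C6 | C=C(C)[C@@H](C[C@@H]3O[C@]3(C)C(=O)OC)C/C=C2\C[C@H](CCC4(C)OCCO4)OC2=O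
A2 | alternative 2 | β,γ-unsaturated macrocyclic lactone with the C2=C3 alkene (either geometry) | C=C(C)[C@@H]1C=CC2C[C@H](C[C@H](C(=O)OC)C(=O)CC(=O)[C@@]3(C)O[C@H]3C1)OC2=O
A3 | alternative 3 | isoxazole-bridged macrocyclic lactone | C=C(C)[C@@H]1C/C=C2\C[C@H](C[C@H](C(=O)OC)c4cc(on4)[C@@]3(C)O[C@H]3C1)OC2=O
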